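**Retrosynthetic overview**

1. Atom numbers follow the order of the atoms in the target SMILES (C1 to C28). The strategy rests on ring B (C8–C9–C10–C12–C17–C18–C20): it holds both carbonyl carbons C10 and C18 on benzene ring A, so it is the five-membered ring of an indane-1,3-dione (C9, C10, C12, C17, C18) widened by the two carbons C8 and C20.
2. The furan (C5, O6, C7, C8, C20) comes from cyclodehydration of the C7 hydroxyl onto the C5 ketone of hydroquinone 16, which comes from Na2S2O4 reduction of quinone 15.
3. 15 comes from ynedione 12: the triketone carbanion C9 adds to C8 (closing ring D, C7–C8–C9–C21–C23–C28) and the alkyne carbons C8 and C20 are inserted into the C9–C18 bond (new bonds C8–C9 and C18–C20).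
4. 12 comes from oxidation of carbinol 11, made from Weinreb amide 6 and alkynol 9 (bond C7–C8); 6 comes from indane-1,3-dione 4 and acid 3 (bond C9–C21); 9 comes from ethynylmagnesium bromide and 3-methylbut-2-enal.
5. Order of rings: A and E are bought, D and then B form in step 6, the furan closes last in step 8.

Key step: step 6

Assumption: radermachol is taken as the chelated C10–OH/C21=O tautomer of the target SMILES; the C21–OH/C10=O form that the furan closure delivers first is the same compound by proton shift.

**Route**

Step 1
Reactants: 1 phthalic anhydride; 2 N,O-dimethylhydroxylamine hydrochloride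
Product: 3 2-[methoxy(methyl)carbamoyl]benzoic acid
Conditions: Et3N (2.2 equiv), CH2Cl2, 0 °C → rt; cold dilute HCl wash, used promptly
Reagents that add atoms: none
Why: Aminolysis of a cyclic anhydride should stop cleanly at the mono-amide acid, because the carboxylate that is set free is no longer an acylating agent.

Step 2
Reactants: 3 2-[methoxy(methyl)carbamoyl]benzoic acid; 4 indane-1,3-dione
Product: 6 2-{2-[methoxy(methyl)carbamoyl]benzoyl}indane-1,3-dione, via enol ester 5 (not isolated)
Conditions: DCC, DMAP, Et3N, CH2Cl2, 0 °C → rt; 1 M HCl work-up
Reagents that add atoms: none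
Why: Carbodiimide activation should give the enol ester of 4 and DMAP then moves the acyl group from oxygen to carbon (Steglich-type O-to-C acyl shift, the known direct C-acylation of cyclic 1,3-diones), ending in the strongly stabilised triketone while the Weinreb amide stays untouched.

Step 3
Reactants: 7 ethynylmagnesium bromide; 8 3-methylbut-2-enal
Product: 9 rac-5-methylhex-4-en-1-yn-3-ol
Conditions: THF, 0 °C; aq NH4Cl
Reagents that add atoms: none
Why: 1,2-Addition of the alkynyl Grignard reagent to the enal carbonyl should give the racemic allylic, propargylic alcohol, whose carbinol centre needs no control because it is oxidised in step 5.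

Step 4
Reactants: 6 2-{2-[methoxy(methyl)carbamoyl]benzoyl}indane-1,3-dione; 9 rac-5-methylhex-4-en-1-yn-3-ol
Product: 11 rac-2-[2-(4-hydroxy-6-methylhept-5-en-2-ynoyl)benzoyl]indane-1,3-dione, via tetrahedral lithium adduct 10 (not isolated)
Conditions: 9 (2.5 equiv), n-BuLi (5.0 equiv), THF, −78 → −20 °C; add 6, −78 → −20 °C; inverse quench into cold 1 M HCl
Reagents that add atoms: none
Why: Weinreb ketone synthesis, in which the first equivalent of acetylide only deprotonates the triketone (its anion is inert to nucleophiles) and the C,O-dilithio alkynol then adds to the amide to give a chelated tetrahedral adduct that releases the ynone C7(=O)–C8≡C20 only in the acidic quench, where the liberated amine is protonated and cannot add to the ynone; this is preferred to a carbonylative coupling of an ortho-haloaroyl triketone, in which the acylpalladium would be captured by the neighbouring enolate oxygen.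

Step 5
Reactants: 11 rac-2-[2-(4-hydroxy-6-methylhept-5-en-2-ynoyl)benzoyl]indane-1,3-dione
Product: 12 2-[2-(6-methyl-4-oxohept-5-en-2-ynoyl)benzoyl]indane-1,3-dione
Conditions: Dess–Martin periodinane (1.2 equiv), CH2Cl2, 0 °C; aq Na2S2O3 buffered at pH 5; crude product used at once
Reagents that add atoms: none
Why: Dess–Martin oxidation of a doubly activated (allylic and propargylic) secondary alcohol should be fast under mildly acidic, base-free conditions, in which the triketone stays protonated and does not yet attack the very electrophilic ynedione.

Step 6
Reactants: 12 2-[2-(6-methyl-4-oxohept-5-en-2-ynoyl)benzoyl]indane-1,3-dione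
Product: 15 ring-expanded naphthoquinone (rings A/B/D/E; keto form with C20–H; racemic), via spiro allenolate 13 (not isolated), via cyclobutene alkoxide 14 (not isolated)
Conditions: Cs2CO3 (1.2 equiv), dry MeCN (0.01 M), 0 °C → rt; then cold 1 M HCl
Reagents that add atoms: none
Why: Cs2CO3 should ionise the triketone completely (pKa about 3), and the carbanion C9 adds to C8 of the ynedione, the carbon β to the C5 ketone, closing ring D in the 6-exo-dig mode and leaving an allenolate centred on C20. In the aprotic medium this allenolate attacks the indanedione carbonyl C18 (4-exo-trig; C10 and C18 are equivalent by symmetry) to give a cyclobutene alkoxide, and retro-aldol cleavage of C9–C18 turns the five-membered ring into seven-membered ring B and leaves a highly delocalised anion that is protonated at C20 on acidification. The closest known reaction type is the base-mediated two-carbon ring expansion of cyclic 1,3-dicarbonyl compounds by activated alkynes (Michael addition, cyclobutene aldol, retro-aldol), run here intramolecularly. The only new stereocentre, C20, is enolisable and forms as a racemate that is erased in the furan, so no control is needed. The step needs carbon rather than oxygen attack of the triketonate and attack at C8 rather than C20: the six-membered transition state favours C8 over the seven-membered alternative, oxygen adducts can revert at the allenolate stage while only the carbon adduct is drained irreversibly by the ring expansion, and the ring D carbonyl C21 cannot be reached by C20 because that would place the C8=C20 double bond at a bridgehead. Release of cyclobutene strain and formation of the naphthoquinone drive the fragmentation.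

Step 7
Reactants: 15 ring-expanded naphthoquinone
Product: 16 hydroquinone (C7–OH and C21–OH on aromatic ring D; racemic at C20)
Conditions: Na2S2O4 (3 equiv), THF/H2O, rt, argon; crude product kept under argon
Reagents that add atoms: none
Why: Sodium dithionite should reduce the 1,4-naphthoquinone to the hydroquinone at room temperature and leave the aryl ketones and the β,β-disubstituted enone untouched.

Step 8
Reactants: 16 hydroquinone
Product: 17 radermachol
Conditions: TsOH·H2O (10 mol %), toluene, 60 °C, argon
Reagents that add atoms: none
Why: Acid-catalysed cyclodehydration of an ortho-hydroxyaryl ketone (Paal–Knorr-type furan synthesis), in which the C7 hydroxyl adds to the C5 ketone in a 5-exo mode and loss of water aromatises the furan (C5, O6, C7, C8, C20), after which proton shift within the C21–OH/C10=O chelate gives the tautomer of the target; the C18 ketone cannot compete because an O–C18 bond would create a bridged ring.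

**Compound list**

1 | phthalic anhydride (2-benzofuran-1,3-dione) | O=C1OC(=O)c2ccccc12 | starting material
2 | N,O-dimethylhydroxylamine hydrochloride | CNOC.Cl | starting material
3 | 2-[methoxy(methyl)carbamoyl]benzoic acid | CON(C)C(=O)c1ccccc1C(=O)O | intermediate
4 | indane-1,3-dione | O=C1CC(=O)c2ccccc12 | starting material
5 | 1-oxo-1H-inden-3-yl 2-[methoxy(methyl)carbamoyl]benzoate (enol ester, not isolated) | CON(C)C(=O)c1ccccc1C(=O)OC1=CC(=O)c2ccccc12 | intermediate
6 | 2-{2-[methoxy(methyl)carbamoyl]benzoyl}indane-1,3-dione (drawn as triketone; present as the exocyclic enol) | CON(C)C(=O)c1ccccc1C(=O)C1C(=O)c2ccccc2C1=O | intermediate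
7 | ethynylmagnesium bromide | C#C[Mg]Br | starting material
8 | 3-methylbut-2-enal | CC(C)=CC=O | starting material
9 | rac-5-methylhex-4-en-1-yn-3-ol | CC(C)=CC(O)C#C | intermediate
10 | trilithium salt of the tetrahedral adduct at C7 (N-methoxy-N-methylamino alkoxide, C5 alkoxide, triketonate; mixture of diastereomers; not isolated) | CC(C)=CC([O-])C#CC([O-])(N(C)OC)c1ccccc1C(=O)[C-]1C(=O)c2ccccc2C1=O.[Li+].[Li+].[Li+] | intermediate
11 | rac-2-[2-(4-hydroxy-6-methylhept-5-en-2-ynoyl)benzoyl]indane-1,3-dione | CC(C)=CC(O)C#CC(=O)c1ccccc1C(=O)C1C(=O)c2ccccc2C1=O | intermediate
12 | 2-[2-(6-methyl-4-oxohept-5-en-2-ynoyl)benzoyl]indane-1,3-dione (key-step precursor) | CC(C)=CC(=O)C#CC(=O)c1ccccc1C(=O)C1C(=O)c2ccccc2C1=O | intermediate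
13 | caesium allenolate of the spiro Michael adduct: ring D closed, C9 spiro to the intact indane-1,3-dione, C8=C20=C5(O−) (not isolated) | CC(C)=CC([O-])=C=C1C(=O)c2ccccc2C(=O)C12C(=O)c3ccccc3C2=O.[Cs+] | intermediate
14 | caesium cyclobutene alkoxide: four-membered ring C8=C20–C18(O−)–C9, cis-fused to the indanone ring (racemic, one enantiomer drawn; not isolated) | CC(C)=CC(=O)C1=C2C(=O)c3ccccc3C(=O)[C@@]24C(=O)c5ccccc5[C@@]14[O-].[Cs+] | intermediate
15 | ring-expanded naphthoquinone: 1,4-naphthoquinone whose C2 and C3 are bridged by –C(=O)–(1,2-phenylene)–C(=O)–CH(COCH=CMe2)–, the CH (C20) on C3 (racemic, enolisable; key-step product) | CC(C)=CC(=O)C1C(=O)c2ccccc2C(=O)C2=C1C(=O)c1ccccc1C2=O | intermediate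
16 | hydroquinone of 15 (naphthalene-1,4-diol, same bridge; racemic at C20) | CC(C)=CC(=O)C1C(=O)c2ccccc2C(=O)c2c1c(O)c1ccccc1c2O | intermediate
17 | radermachol | CC(C)=Cc1oc2c3c(c(O)c4ccccc4c(=O)c13)C(=O)c1ccccc1-2 | target

**Step count**

Total steps: 8. Longest linear sequence: 7 (steps 1, 2, 4, 5, 6, 7, 8).

**Steps most likely to fail**

Step 6. The cascade may stop short if the triketonate attacks through oxygen, or if the allenolate is protonated before the four-membered ring closes. Either path would end in a simple cyclisation product without ring enlargement. The fallback sets out from phthalic anhydride 1 and comes back at radermachol 17; it builds ring B by a double Friedel–Crafts acylation instead of alkyne insertion. Conjugate addition of the kinetic trimethylsilyl enol ether of 4-methylpentan-2-one to 1,4-naphthoquinone (BF3·OEt2, CH2Cl2, −78 °C) should give 2-(4-methyl-2-oxopentyl)naphthalene-1,4-diol F1. Warming F1 with TsOH should cyclodehydrate it to 2-(2-methylpropyl)naphtho[1,2-b]furan-5-ol F2. Fusion of F2 with 1 in an AlCl3–NaCl melt should acylate furan C3 and naphthalene C4 with the two carbonyl groups of 1, closing the seven-membered ring to the 2-(2-methylpropyl) analogue of radermachol F3. Radical bromination at the furylic CH2 (NBS, AIBN, PhCF3, 80 °C) should give the 1-bromo-2-methylpropyl compound F4, and dehydrobromination with DBU should give 17.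

Step 5. The free-acid ynedione may ionise and cyclise in an uncontrolled way during oxidation or work-up, and the enolised triketone carbon may itself be oxidised. The fallback sets out from hydroxy ynone 11 and comes back at quinone 15. The acidic enol of 11 is silylated selectively (i-Pr3SiCl, 2,6-lutidine, CH2Cl2, 0 °C; the neutral secondary alcohol should not react with the chlorosilane under these conditions) to the enol triisopropylsilyl ether F5. The carbinol of F5, now in a neutral and non-chelating molecule, is oxidised with activated MnO2 in CH2Cl2 to the silyl-masked ynedione F6. Anhydrous CsF in MeCN then removes silicon, and the caesium triketonate that is released should enter the ring-expansion cascade at once through 13 and 14, so that the free-acid ynedione is never handled.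

Step 4. Addition of the poorly soluble dilithio alkynol to the hindered, ortho-disubstituted amide may be incomplete, and the amine liberated at the quench may add to the ynone. The fallback sets out from Weinreb amide 6 and comes back at ynedione 12. The amide is reduced to the aldehyde (NaH, then i-Bu2AlH, THF, −78 °C; the sodium triketonate should not be reduced) to give 2-(2-formylbenzoyl)indane-1,3-dione F7. The dilithio derivative of 9 should add to this far more electrophilic carbonyl at −78 °C to give the bis-carbinol F8 (mixture of diastereomers), with no amine present at the quench. Dess–Martin periodinane (2.5 equiv, CH2Cl2, 0 °C) should then oxidise both propargylic carbinols in one operation to 12.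

**Further compounds**

F1 | step 6 | 2-(4-methyl-2-oxopentyl)naphthalene-1,4-diol | CC(C)CC(=O)Cc1cc(O)c2ccccc2c1O
F2 | step 6 | 2-(2-methylpropyl)naphtho[1,2-b]furan-5-ol | CC(C)Cc1cc2cc(O)c3ccccc3c2o1
F3 | step 6 | 2-(2-methylpropyl) analogue of radermachol | CC(C)Cc1oc2c3c(c(O)c4ccccc4c(=O)c13)C(=O)c1ccccc1-2
F4 | step 6 | 2-(1-bromo-2-methylpropyl) analogue of radermachol (racemic) | CC(C)C(Br)c1oc2c3c(c(O)c4ccccc4c(=O)c13)C(=O)c1ccccc1-2
F5 | step 5 | enol triisopropylsilyl ether of 11 (silicon on the exocyclic enol oxygen at C21; racemic) | CC(C)=CC(O)C#CC(=O)c1ccccc1C(O[Si](C(C)C)(C(C)C)C(C)C)=C1C(=O)c2ccccc2C1=O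
F6 | step 5 | enol triisopropylsilyl ether of 12 | CC(C)=CC(=O)C#CC(=O)c1ccccc1C(O[Si](C(C)C)(C(C)C)C(C)C)=C1C(=O)c2ccccc2C1=O
F7 | step 4 | 2-(2-formylbenzoyl)indane-1,3-dione | O=Cc1ccccc1C(=O)C1C(=O)c2ccccc2C1=O
F8 | step 4 | 2-[2-(1,4-dihydroxy-6-methylhept-5-en-2-ynyl)benzoyl]indane-1,3-dione (mixture of diastereomers) | CC(C)=CC(O)C#CC(O)c1ccccc1C(=O)C1C(=O)c2ccccc2C1=O
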